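**Strategy.** Everything rests on disconnecting C1–C6, the bond shared by the cyclohexene ring and the oxirane (C1 quaternary with CH2OBz, C6 allylic to C4=C5). An open-chain Z-allylic bromide carrying the C1 ketone is closed in one operation by a sulfur-ylide epoxy-annulation: the tetrahydrothiophenium ylide carbon C6 adds to the C1 carbonyl (carbocycle) and the resulting alkoxide expels the sulfide (epoxide), fixing C1 and C6 relative to C2/C3. The acyclic precursor is a 1-benzoyloxy-2-ketone with two silyl-protected erythro carbinols; its stereocentres come from a proline-catalysed aldol of dihydroxyacetone acetonide with an ynal, and Lindlar reduction supplies the Z-alkene.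

Key step: step 9

Remark: atom numbers C1–C7 refer throughout to the target skeleton (C1 quaternary oxirane carbon, C2 CHOH, C3 CHOBz, C4=C5, C6 oxirane CH, C7 the CH2OBz carbon); compounds 1, 3 and 11 are assumed to be purchased.

Step 1
Reactants: 1 1-methoxy-4-[(prop-2-yn-1-yloxy)methyl]benzene (PMB propargyl ether)
Product: 2 4-[(4-methoxybenzyl)oxy]but-2-ynal
Conditions: n-BuLi, THF, −78 °C; DMF, −78 → 0 °C; reverse quench into 10% aq. KH2PO4
Reagents that add atoms: N,N-dimethylformamide, CN(C)C=O
Why: Formylation of a lithium acetylide: n-BuLi removes the alkyne proton, the acetylide adds to DMF, and the hemiaminal alkoxide releases the ynal only on the buffered reverse quench, so the liberated dimethylamine should not add to the triple bond.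

Step 2
Reactants: 2 4-[(4-methoxybenzyl)oxy]but-2-ynal; 3 2,2-dimethyl-1,3-dioxan-5-one
Product: 4 (4S)-4-[(1S)-1-hydroxy-4-[(4-methoxybenzyl)oxy]but-2-yn-1-yl]-2,2-dimethyl-1,3-dioxan-5-one
Conditions: L-proline (30 mol%), DMF, 4 °C
Reagents that add atoms: none
Why: Proline-catalysed direct asymmetric aldol (enamine catalysis): the ring-fixed E-enamine of 3 should add to the Re face of the non-enolisable ynal in a chair-like transition state organised by the carboxylic acid hydrogen bond, giving the anti adduct and setting C2 (S) and C3 (S).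

Step 3
Reactants: 4 (4S)-4-[(1S)-1-hydroxy-4-[(4-methoxybenzyl)oxy]but-2-yn-1-yl]-2,2-dimethyl-1,3-dioxan-5-one
Product: 5 (3S,4S)-1,3,4-trihydroxy-7-[(4-methoxybenzyl)oxy]hept-5-yn-2-one
Conditions: 1 M aq. HCl, THF, rt
Reagents that add atoms: none
Why: Acid-catalysed acetal hydrolysis: the 1,3-dioxan-5-one acetonide is cleaved by dilute acid at room temperature, while the PMB ether and alkyne are stable and no base is present that could cause retro-aldol cleavage or epimerisation at C2.

Step 4
Reactants: 5 (3S,4S)-1,3,4-trihydroxy-7-[(4-methoxybenzyl)oxy]hept-5-yn-2-one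
Product: 6 (3S,4S)-3,4-dihydroxy-7-[(4-methoxybenzyl)oxy]-2-oxohept-5-yn-1-yl benzoate
Conditions: BzCl (1.05 equiv), 2,4,6-collidine, CH2Cl2/THF, −40 °C
Reagents that add atoms: benzoyl chloride, O=C(Cl)c1ccccc1
Why: Kinetically selective O-acylation with an acid chloride and a hindered pyridine base: at low temperature the primary C7 hydroxyl should be benzoylated much faster than the two secondary hydroxyls.

Step 5
Reactants: 6 (3S,4S)-3,4-dihydroxy-7-[(4-methoxybenzyl)oxy]-2-oxohept-5-yn-1-yl benzoate
Product: 7 (3S,4S)-7-[(4-methoxybenzyl)oxy]-2-oxo-3,4-bis[(triethylsilyl)oxy]hept-5-yn-1-yl benzoate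
Conditions: TESOTf (2.5 equiv), 2,6-lutidine, CH2Cl2, −78 °C
Reagents that add atoms: triethylsilyl trifluoromethanesulfonate, CC[Si](CC)(CC)OS(=O)(=O)C(F)(F)F
Why: Silyl ether formation with a silyl triflate and a hindered base: both secondary hydroxyls should be silylated at −78 °C faster than the ketone is enolised, which blocks retro-aldol cleavage and leaves C2 and C3 with oxygens that are poor leaving groups yet fluoride-labile.

Step 6
Reactants: 7 (3S,4S)-7-[(4-methoxybenzyl)oxy]-2-oxo-3,4-bis[(triethylsilyl)oxy]hept-5-yn-1-yl benzoate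
Product: 8 (3S,4S)-7-hydroxy-2-oxo-3,4-bis[(triethylsilyl)oxy]hept-5-yn-1-yl benzoate
Conditions: DDQ, CH2Cl2/pH 7 phosphate buffer (10:1), 0 °C
Reagents that add atoms: none
Why: Oxidative PMB ether cleavage: DDQ oxidises the electron-rich benzylic ether to an oxocarbenium ion that water hydrolyses, the buffer protects the TES ethers, and a propargylic alcohol is inert to DDQ.

Step 7
Reactants: 8 (3S,4S)-7-hydroxy-2-oxo-3,4-bis[(triethylsilyl)oxy]hept-5-yn-1-yl benzoate
Product: 9 (3S,4S,5Z)-7-hydroxy-2-oxo-3,4-bis[(triethylsilyl)oxy]hept-5-en-1-yl benzoate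
Conditions: H2 (1 atm), Pd/CaCO3 poisoned with Pb(OAc)2, quinoline, EtOAc, rt
Reagents that add atoms: none
Why: Lindlar semi-hydrogenation: syn delivery of hydrogen on the lead-poisoned palladium surface should stop at the cis-alkene, giving the Z geometry of C4=C5 that the ring closure requires.

Step 8
Reactants: 9 (3S,4S,5Z)-7-hydroxy-2-oxo-3,4-bis[(triethylsilyl)oxy]hept-5-en-1-yl benzoate
Product: 10 (3S,4S,5Z)-7-bromo-2-oxo-3,4-bis[(triethylsilyl)oxy]hept-5-en-1-yl benzoate
Conditions: CBr4, PPh3, 2,6-lutidine, CH2Cl2, −20 °C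
Reagents that add atoms: carbon tetrabromide, BrC(Br)(Br)Br
Why: Appel reaction: the primary allylic alcohol is converted through its alkoxyphosphonium ion into the bromide by SN2 displacement, with lutidine scavenging HBr so that the TES ethers and the Z-alkene should survive.

Step 9
Reactants: 10 (3S,4S,5Z)-7-bromo-2-oxo-3,4-bis[(triethylsilyl)oxy]hept-5-en-1-yl benzoate; 11 tetrahydrothiophene
Product: 15 [(1R,2S,3S,6R)-2,3-bis[(triethylsilyl)oxy]-7-oxabicyclo[4.1.0]hept-4-en-1-yl]methyl benzoate, via tetrahydrothiophenium bromide 12 (not isolated), via allyl sulfonium ylide 13 (not isolated), via oxido-sulfonium betaine 14 (not isolated)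
Conditions: tetrahydrothiophene (3 equiv), MeCN, rt; then Cs2CO3, high dilution, 0 °C → rt
Reagents that add atoms: none
Why: S-Alkylation of tetrahydrothiophene by the allylic bromide gives sulfonium salt 12, whose most acidic position (C6, allylic and next to S+) is deprotonated by Cs2CO3; the semi-stabilised allyl ylide 13 adds through C6 to the activated C1 ketone and the alkoxide of betaine 14 then displaces tetrahydrothiophene. This is an intramolecular Corey–Chaykovsky epoxidation, the closest known reaction types being sulfonium-ylide epoxy-annulations of tethered ketones and sulfide-mediated allyl-ylide epoxidations. The carbocycle closes by 6-exo-trig attack of C6 on the carbonyl with the allyl π-system inside the forming ring (possible only because C4=C5 is Z), and the oxirane closes 3-exo-tet with inversion at C6, so the epoxide is necessarily cis-fused. C1 and C6 are controlled by the C2/C3 centres: only betaines with O− and S+ trans-diaxial can close, addition of a semi-stabilised ylide to a ketone should be reversible, and the betaine leading to the all-cis epoxide reaches that arrangement with C2–OTES and CH2OBz equatorial and the new C1–C6 bond anti to the C2–O bond, whereas the other must hold C2–OTES syn-axial to the departing sulfonium. The step needs ylide formation in preference to ketone enolisation (secured by the more acidic allylic sulfonium and the mild carbonate base), attack through C6 rather than C4 (which would give a four-membered ring) and no 1,4-elimination across the ylide (secured by the silyl ether, a poor leaving group, at C3).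

Step 10
Reactants: 15 [(1R,2S,3S,6R)-2,3-bis[(triethylsilyl)oxy]-7-oxabicyclo[4.1.0]hept-4-en-1-yl]methyl benzoate
Product: 16 [(1S,2S,3S,6R)-2,3-dihydroxy-7-oxabicyclo[4.1.0]hept-4-en-1-yl]methyl benzoate
Conditions: HF·pyridine, pyridine, THF, 0 °C
Reagents that add atoms: none
Why: Fluoride-mediated desilylation: buffered HF·pyridine should cleave both TES ethers under non-basic conditions, so neither benzoate migration nor opening of the vinyl epoxide is expected.

Step 11
Reactants: 16 [(1S,2S,3S,6R)-2,3-dihydroxy-7-oxabicyclo[4.1.0]hept-4-en-1-yl]methyl benzoate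
Product: 17 [(1S,2S,3S,6R)-3-(benzoyloxy)-2-hydroxy-7-oxabicyclo[4.1.0]hept-4-en-1-yl]methyl benzoate
Conditions: BzCl (1.1 equiv), pyridine, CH2Cl2, −40 °C
Reagents that add atoms: benzoyl chloride, O=C(Cl)c1ccccc1
Why: Kinetically regioselective O-benzoylation: the allylic C3 hydroxyl, flanked only by CH groups, should be acylated faster than the C2 hydroxyl, which is neopentyl-like next to the fully substituted C1.

**Compound list**

1 | 1-methoxy-4-[(prop-2-yn-1-yloxy)methyl]benzene | C#CCOCc1ccc(OC)cc1 | starting material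
2 | 4-[(4-methoxybenzyl)oxy]but-2-ynal | O=CC#CCOCc1ccc(OC)cc1 | intermediate
3 | 2,2-dimethyl-1,3-dioxan-5-one | CC1(C)OCC(=O)CO1 | starting material
4 | (4S)-4-[(1S)-1-hydroxy-4-[(4-methoxybenzyl)oxy]but-2-yn-1-yl]-2,2-dimethyl-1,3-dioxan-5-one | CC1(C)OCC(=O)[C@@H](O1)[C@@H](O)C#CCOCc1ccc(OC)cc1 | intermediate
5 | (3S,4S)-1,3,4-trihydroxy-7-[(4-methoxybenzyl)oxy]hept-5-yn-2-one | OCC(=O)[C@@H](O)[C@@H](O)C#CCOCc1ccc(OC)cc1 | intermediate
6 | (3S,4S)-3,4-dihydroxy-7-[(4-methoxybenzyl)oxy]-2-oxohept-5-yn-1-yl benzoate | O=C(OCC(=O)[C@@H](O)[C@@H](O)C#CCOCc1ccc(OC)cc1)c1ccccc1 | intermediate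
7 | (3S,4S)-7-[(4-methoxybenzyl)oxy]-2-oxo-3,4-bis[(triethylsilyl)oxy]hept-5-yn-1-yl benzoate | O=C(OCC(=O)[C@@H](O[Si](CC)(CC)CC)[C@@H](O[Si](CC)(CC)CC)C#CCOCc1ccc(OC)cc1)c1ccccc1 | intermediate
8 | (3S,4S)-7-hydroxy-2-oxo-3,4-bis[(triethylsilyl)oxy]hept-5-yn-1-yl benzoate | O=C(OCC(=O)[C@@H](O[Si](CC)(CC)CC)[C@@H](O[Si](CC)(CC)CC)C#CCO)c1ccccc1 | intermediate
9 | (3S,4S,5Z)-7-hydroxy-2-oxo-3,4-bis[(triethylsilyl)oxy]hept-5-en-1-yl benzoate | O=C(OCC(=O)[C@@H](O[Si](CC)(CC)CC)[C@@H](O[Si](CC)(CC)CC)/C=C\CO)c1ccccc1 | intermediate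
10 | (3S,4S,5Z)-7-bromo-2-oxo-3,4-bis[(triethylsilyl)oxy]hept-5-en-1-yl benzoate | O=C(OCC(=O)[C@@H](O[Si](CC)(CC)CC)[C@@H](O[Si](CC)(CC)CC)/C=C\CBr)c1ccccc1 | intermediate
11 | tetrahydrothiophene | C1CCSC1 | starting material
12 | 1-[(2Z,4S,5S)-7-(benzoyloxy)-6-oxo-4,5-bis[(triethylsilyl)oxy]hept-2-en-1-yl]thiolan-1-ium bromide | O=C(OCC(=O)[C@@H](O[Si](CC)(CC)CC)[C@@H](O[Si](CC)(CC)CC)/C=C\C[S+]1CCCC1)c1ccccc1.[Br-] | intermediate
13 | sulfonium ylide of 12 (carbanion at C6, Z-alkene retained) | O=C(OCC(=O)[C@@H](O[Si](CC)(CC)CC)[C@@H](O[Si](CC)(CC)CC)/C=C\[CH-][S+]1CCCC1)c1ccccc1 | intermediate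
14 | betaine: 1-[(benzoyloxy)methyl]-6-(thiolan-1-ium-1-yl)-2,3-bis[(triethylsilyl)oxy]cyclohex-4-en-1-olate, O− at C1 on the face of the C2 and C3 silyloxy groups, S+ at C6 on the opposite face | O=C(OC[C@@]1([O-])[C@@H]([S+]2CCCC2)C=C[C@H](O[Si](CC)(CC)CC)[C@@H]1O[Si](CC)(CC)CC)c1ccccc1 | intermediate
15 | [(1R,2S,3S,6R)-2,3-bis[(triethylsilyl)oxy]-7-oxabicyclo[4.1.0]hept-4-en-1-yl]methyl benzoate | O=C(OC[C@@]12O[C@@H]1C=C[C@H](O[Si](CC)(CC)CC)[C@@H]2O[Si](CC)(CC)CC)c1ccccc1 | intermediate
16 | [(1S,2S,3S,6R)-2,3-dihydroxy-7-oxabicyclo[4.1.0]hept-4-en-1-yl]methyl benzoate | O=C(OC[C@@]12O[C@@H]1C=C[C@H](O)[C@@H]2O)c1ccccc1 | intermediate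
17 | [(1S,2S,3S,6R)-3-(benzoyloxy)-2-hydroxy-7-oxabicyclo[4.1.0]hept-4-en-1-yl]methyl benzoate | O=C(OC[C@@]12O[C@@H]1C=C[C@H](OC(=O)c1ccccc1)[C@@H]2O)c1ccccc1 | target

Total step count: 11. Longest linear sequence: 11 steps (1 → 17).

**Steps most likely to fail**

1) Step 9. The ylide may add to the other carbonyl face, or the other trans-betaine may close, giving the epoxide on the face opposite to the C2/C3 oxygens. Enolisation of the α-benzoyloxy ketone or E/Z isomerisation of the ylide would divert material to oligomers. The fallback sets out from bromide 10. Triphenylphosphine in MeCN should give the (Z)-allylic triphenylphosphonium bromide F1. KOtBu in THF (−78 → 0 °C) generates the phosphonium ylide F2, which forms the same C1–C6 bond by intramolecular Wittig olefination of the C1 ketone to give [(5S,6R)-5,6-bis[(triethylsilyl)oxy]cyclohexa-1,3-dien-1-yl]methyl benzoate F3. TBAF buffered with AcOH should give the cis-dienediol F4, to be used at once because such dienediols aromatise easily. Epoxidation with VO(acac)2 and t-BuOOH, directed by the allylic C2 hydroxyl to its own face of the more substituted C1=C6 bond, should then give epoxy diol 16, where the route is rejoined.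

2) Step 11. Acylation may lose regiocontrol (C2 ester or diester), and the benzoate may migrate between the cis hydroxyls under basic conditions. The fallback sets out from bis-silyl ether 15 and moves the regiochemical decision from acylation to desilylation. A limited amount of HF·pyridine at −20 °C should cleave the less hindered allylic C3 silyl ether first, giving the 3-hydroxy 2-O-triethylsilyl compound F5, which can be purified and its structure confirmed. BzCl/DMAP/pyridine then benzoylates the only free hydroxyl to give the 3-benzoate 2-O-triethylsilyl compound F6. HF·pyridine at 0 °C removes the last silyl group under non-basic conditions and gives target 17 directly.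

3) Step 2. The secondary amine catalyst may be consumed by conjugate addition to the ynal, and the slim alkynyl group may erode the anti selectivity. The fallback sets out from ynal 2 and ketone 3 and uses no amine. Cy2BCl/Et3N (Et2O, −78 °C) converts 3 into its dicyclohexylboron enolate F7. This ring-fixed E-enolate should add to 2 through a closed six-membered chair transition state to give the anti adduct in racemic form, that is 4 together with its enantiomer F8. Immobilised Candida antarctica lipase B with vinyl acetate is expected, by the empirical size rule for lipase acylation of secondary alcohols, to acetylate the (R)-carbinol enantiomer to the acetate F9. Unreacted 4 is separated and re-enters the route at 4.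

**Further compounds**

F1 | step 9 | [(2Z,4S,5S)-7-(benzoyloxy)-6-oxo-4,5-bis[(triethylsilyl)oxy]hept-2-en-1-yl]triphenylphosphonium bromide | O=C(OCC(=O)[C@@H](O[Si](CC)(CC)CC)[C@@H](O[Si](CC)(CC)CC)/C=C\C[P+](c1ccccc1)(c1ccccc1)c1ccccc1)c1ccccc1.[Br-]
F2 | step 9 | phosphonium ylide of F1 (carbanion at C6) | O=C(OCC(=O)[C@@H](O[Si](CC)(CC)CC)[C@@H](O[Si](CC)(CC)CC)/C=C\[CH-][P+](c1ccccc1)(c1ccccc1)c1ccccc1)c1ccccc1
F3 | step 9 | [(5S,6R)-5,6-bis[(triethylsilyl)oxy]cyclohexa-1,3-dien-1-yl]methyl benzoate | O=C(OCC1=CC=C[C@H](O[Si](CC)(CC)CC)[C@@H]1O[Si](CC)(CC)CC)c1ccccc1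
F4 | step 9 | [(5S,6R)-5,6-dihydroxycyclohexa-1,3-dien-1-yl]methyl benzoate | O=C(OCC1=CC=C[C@H](O)[C@@H]1O)c1ccccc1
F5 | step 11 | [(1R,2S,3S,6R)-3-hydroxy-2-[(triethylsilyl)oxy]-7-oxabicyclo[4.1.0]hept-4-en-1-yl]methyl benzoate | O=C(OC[C@@]12O[C@@H]1C=C[C@H](O)[C@@H]2O[Si](CC)(CC)CC)c1ccccc1
F6 | step 11 | [(1R,2S,3S,6R)-3-(benzoyloxy)-2-[(triethylsilyl)oxy]-7-oxabicyclo[4.1.0]hept-4-en-1-yl]methyl benzoate | O=C(OC[C@@]12O[C@@H]1C=C[C@H](OC(=O)c1ccccc1)[C@@H]2O[Si](CC)(CC)CC)c1ccccc1
F7 | step 2 | dicyclohexylboron enolate of 3: 5-[(dicyclohexylboranyl)oxy]-2,2-dimethyl-4H-1,3-dioxine | CC1(C)OCC(OB(C2CCCCC2)C2CCCCC2)=CO1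
F8 | step 2 | (4R)-4-[(1R)-1-hydroxy-4-[(4-methoxybenzyl)oxy]but-2-yn-1-yl]-2,2-dimethyl-1,3-dioxan-5-one (enantiomer of 4) | CC1(C)OCC(=O)[C@H](O1)[C@H](O)C#CCOCc1ccc(OC)cc1
F9 | step 2 | (1R)-1-[(4R)-2,2-dimethyl-5-oxo-1,3-dioxan-4-yl]-4-[(4-methoxybenzyl)oxy]but-2-yn-1-yl acetate | CC1(C)OCC(=O)[C@H](O1)[C@H](OC(C)=O)C#CCOCc1ccc(OC)cc1
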